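Numbering: dioxolane O1, O2, C3 (Me, CH2CO2Me), C4, C5 (Me, side chain C1′–C15′ counted from C5).
Cuts, in retrosynthetic order: C9′=C10′ (Julia–Kocienski), C7′=C8′ (cross-metathesis), C3–CH2CO2Me (ketene acetal on the C3 cation), C5–O1 with C3–O2 (key step), then in the open chain C3–CH3 (methyl Grignard on a Weinreb amide) and C5–C1′ (carbocupration).
Enabling feature: the O1-bearing quaternary C5 is β to C3 through C4, so with C3 as a ketone carbonyl the ring O1–O2–C3–C4–C5 is the cyclic peroxy-hemiketal of the H2O2 adduct of a β,β-dialkyl enone.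
Forward order: the octenyl chain is joined to a four-carbon ynoate and turned into the E methyl enone (steps 1–3), the only ring closes in step 4, the acetate arm is attached at C3 (steps 5–6), and the side chain is extended at its terminal alkene by two olefinations (steps 7 and 10, sulfone from steps 8–9).
Stereochemistry: C5 (S) from the cinchona amine catalyst acting on the geometrically pure enone; C3 (R) from attack on the planar C3 cation anti to the C5 chain, the epimer being removed by chromatography; 7′E from metathesis, 9′E from the Julia–Kocienski step, 12′Z carried in with (Z)-hex-3-en-1-ol.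

Key step: step 4

Assumption: the quinidine-derived amine salt is taken to deliver hydrogen peroxide to the Si face of the enone β-carbon, the face that gives 5S; if the sense proves opposite, the quinine-derived pseudoenantiomer is used under the same conditions.

Step 1
Reactants: 1 8-bromooct-1-ene; 2 ethyl but-2-ynoate
Product: 4 ethyl (2E)-3-methylundeca-2,10-dienoate, via oct-7-enylmagnesium bromide 3 (not isolated)
Conditions: Mg, THF, 23 °C; CuBr·SMe2 (1 equiv), THF, −40 °C; then 2, −78 °C; MeOH then aq. NH4Cl at −78 °C
Reagents that add atoms: ethyl but-2-ynoate (2), CC#CC(=O)OCC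
Why: Syn carbocupration of the ynoate by the Grignard-derived organocopper reagent, followed by protonation of the alkenylcopper with retention at −78 °C, places the octenyl chain trans to the ester and so fixes the E trisubstituted alkene on which the key step depends.

Step 2
Reactants: 4 ethyl (2E)-3-methylundeca-2,10-dienoate
Product: 5 (2E)-N-methoxy-N,3-dimethylundeca-2,10-dienamide
Conditions: MeNHOMe·HCl, iPrMgCl, THF, −20 → 0 °C; aq. NH4Cl
Reagents that add atoms: N,O-dimethylhydroxylamine hydrochloride, CNOC.Cl
Why: The chloromagnesium amide of N,O-dimethylhydroxylamine acylates with the ester at low temperature (Weinreb amide formation) without conjugate addition to the hindered β-carbon or change of alkene geometry.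

Step 3
Reactants: 5 (2E)-N-methoxy-N,3-dimethylundeca-2,10-dienamide
Product: 6 (3E)-4-methyldodeca-3,11-dien-2-one
Conditions: MeMgBr, THF, 0 °C; aq. NH4Cl
Reagents that add atoms: methylmagnesium bromide, C[Mg]Br
Why: Weinreb ketone synthesis, in which the chelated tetrahedral magnesium intermediate survives until work-up, so the addition stops at the methyl ketone and the E enone is released without over-addition or isomerisation.

Step 4
Reactants: 6 (3E)-4-methyldodeca-3,11-dien-2-one; 7 hydrogen peroxide
Product: 9 (5S)-3,5-dimethyl-5-(oct-7-enyl)-1,2-dioxolan-3-ol (both C3 epimers), via (4S)-4-hydroperoxy-4-methyldodec-11-en-2-one 8 (not isolated)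
Conditions: 9-amino-9-deoxy-epi-quinidine (20 mol %), CF3CO2H (40 mol %), 50% aq. H2O2 (3 equiv), 1,4-dioxane, 30 °C
Reagents that add atoms: hydrogen peroxide (7), OO
Why: Proposed new method: the primary amine of the catalyst condenses with the methyl ketone of 6 to an iminium ion, hydrogen peroxide adds to its β-carbon (C4 of 6, the later C5) from the Si face within the chiral ion pair, and hydrolysis of the enamine releases hydroperoxy ketone 8; the closest known reaction type is the cinchona primary-amine-catalysed hydroperoxidation of β-monosubstituted aliphatic enones to 3-hydroxy-1,2-dioxolanes, and the base-mediated addition of hydrogen peroxide to β,β-dialkyl enones shows that a fully substituted β-carbon accepts this nucleophile. The ring closes by 5-exo-trig attack of the terminal hydroperoxide oxygen on the ketone carbonyl (O2–C3), a hemiketalisation that withdraws 8 from the reversible conjugate addition. The quaternary centre C5 is the only lasting stereocentre formed and is controlled by the catalyst alone, since 6 is achiral; the hemiketal carbon C3 forms as both epimers and is erased in step 6. The step needs enantiofacial selectivity at a β-carbon whose two alkyl groups differ little in size, and the substrate secures this through the single E geometry set in step 1, which always places the chain anti and the methyl syn to the iminium carbon. It also needs chemoselectivity, which is secured because the isolated terminal alkene does not react with hydrogen peroxide in the absence of a metal or peracid.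

Step 5
Reactants: 9 (5S)-3,5-dimethyl-5-(oct-7-enyl)-1,2-dioxolan-3-ol
Product: 10 (5S)-3-methoxy-3,5-dimethyl-5-(oct-7-enyl)-1,2-dioxolane (both C3 epimers)
Conditions: MeOH, p-TsOH·H2O (cat.), 3 Å sieves, 23 °C
Reagents that add atoms: methanol, CO
Why: Acid-catalysed exchange of the hemiketal hydroxyl for methoxyl (ketalisation of a cyclic peroxy-hemiketal) gives a stable peroxyketal that a Lewis acid can ionise cleanly, while C5 takes no part and keeps its configuration.

Step 6
Reactants: 10 (5S)-3-methoxy-3,5-dimethyl-5-(oct-7-enyl)-1,2-dioxolane; 11 1-(tert-butyldimethylsilyloxy)-1-methoxyethene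
Product: 13 methyl 2-[(3R,5S)-3,5-dimethyl-5-(oct-7-enyl)-1,2-dioxolan-3-yl]acetate, via (5S)-3,5-dimethyl-5-(oct-7-enyl)-1,2-dioxolan-3-ylium ion 12 (not isolated)
Conditions: TiCl4 (1.1 equiv), 11 (3 equiv), CH2Cl2, −78 °C; then H2O; chromatography to remove the C3 epimer
Reagents that add atoms: 1-(tert-butyldimethylsilyloxy)-1-methoxyethene (11), C=C(OC)O[Si](C)(C)C(C)(C)C
Why: TiCl4 ionises the C3 methoxyl to the peroxycarbenium ion 12, which the silyl ketene acetal captures in a Mukaiyama-type addition on the ring face anti to the larger C5 substituent (the octenyl chain), giving 3R; since methyl and a primary alkyl chain differ little in size the preference should be modest and the C3 epimer is separated.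

Step 7
Reactants: 13 methyl 2-[(3R,5S)-3,5-dimethyl-5-(oct-7-enyl)-1,2-dioxolan-3-yl]acetate; 14 (E)-but-2-enal (crotonaldehyde)
Product: 15 methyl 2-[(3R,5S)-3,5-dimethyl-5-[(7E)-9-oxonon-7-enyl]-1,2-dioxolan-3-yl]acetate
Conditions: 14 (5 equiv), second-generation Grubbs catalyst (5 mol %), CH2Cl2, 40 °C
Reagents that add atoms: (E)-but-2-enal (14), C/C=C/C=O
Why: Olefin cross-metathesis of an unhindered terminal alkene with an excess of the electron-poor partner crotonaldehyde is selective for the E enal and is driven by loss of propene, and the ruthenium carbene tolerates dialkyl peroxides and esters.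

Step 8
Reactants: 16 (Z)-hex-3-en-1-ol; 17 2-mercaptobenzothiazole
Product: 18 2-[(3Z)-hex-3-enylsulfanyl]-1,3-benzothiazole
Conditions: PPh3, DIAD, THF, 0 → 23 °C
Reagents that add atoms: 2-mercaptobenzothiazole (17), Sc1nc2ccccc2s1
Why: Mitsunobu thioetherification of a primary alcohol with the acidic heteroaryl thiol runs under neutral conditions and leaves the Z alkene untouched.

Step 9
Reactants: 18 2-[(3Z)-hex-3-enylsulfanyl]-1,3-benzothiazole; 7 hydrogen peroxide
Product: 19 2-[(3Z)-hex-3-enylsulfonyl]-1,3-benzothiazole
Conditions: (NH4)6Mo7O24·4H2O (10 mol %), 30% aq. H2O2 (4 equiv), EtOH, 0 → 23 °C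
Reagents that add atoms: hydrogen peroxide (7), OO
Why: Molybdate-catalysed oxidation with hydrogen peroxide takes the sulfide through the sulfoxide to the sulfone much faster than it epoxidises an unactivated disubstituted alkene.

Step 10
Reactants: 15 methyl 2-[(3R,5S)-3,5-dimethyl-5-[(7E)-9-oxonon-7-enyl]-1,2-dioxolan-3-yl]acetate; 19 2-[(3Z)-hex-3-enylsulfonyl]-1,3-benzothiazole
Product: 20 methyl 2-[(3R,5S)-3,5-dimethyl-5-[(7E,9E,12Z)-pentadeca-7,9,12-trienyl]-1,2-dioxolan-3-yl]acetate
Conditions: NaN(SiMe3)2 (1.1 equiv) added to 15 and 19 (1.2 equiv), THF, −78 → −20 °C; aq. NH4Cl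
Reagents that add atoms: 2-[(3Z)-hex-3-enylsulfonyl]-1,3-benzothiazole (19), CC/C=C\CCS(=O)(=O)c1nc2ccccc2s1
Why: Julia–Kocienski olefination, in which the sulfonyl carbanion adds to the enal, a Smiles rearrangement moves the benzothiazole to oxygen and loss of SO2 and benzothiazolone forms C9′=C10′, with E geometry expected for an alkyl benzothiazolyl sulfone paired with a conjugated aldehyde; forming the anion in the presence of the aldehyde at −78 °C keeps free base away from the base-labile β-peroxy ester.

Compound list
1 | 8-bromooct-1-ene | C=CCCCCCCBr | starting material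
2 | ethyl but-2-ynoate | CC#CC(=O)OCC | starting material
3 | oct-7-enylmagnesium bromide | C=CCCCCCC[Mg]Br | intermediate (not isolated)
4 | ethyl (2E)-3-methylundeca-2,10-dienoate | CCOC(=O)/C=C(\C)CCCCCCC=C | intermediate
5 | (2E)-N-methoxy-N,3-dimethylundeca-2,10-dienamide | CON(C)C(=O)/C=C(\C)CCCCCCC=C | intermediate
6 | (3E)-4-methyldodeca-3,11-dien-2-one | CC(=O)/C=C(\C)CCCCCCC=C | intermediate
7 | hydrogen peroxide | OO | starting material
8 | (4S)-4-hydroperoxy-4-methyldodec-11-en-2-one | C=CCCCCCC[C@@](OO)(C)CC(C)=O | intermediate (not isolated)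
9 | (5S)-3,5-dimethyl-5-(oct-7-enyl)-1,2-dioxolan-3-ol, both C3 epimers | C=CCCCCCC[C@@]1(C)CC(C)(O)OO1 | intermediate
10 | (5S)-3-methoxy-3,5-dimethyl-5-(oct-7-enyl)-1,2-dioxolane, both C3 epimers | C=CCCCCCC[C@@]1(C)CC(C)(OC)OO1 | intermediate
11 | 1-(tert-butyldimethylsilyloxy)-1-methoxyethene | C=C(OC)O[Si](C)(C)C(C)(C)C | starting material
12 | (5S)-3,5-dimethyl-5-(oct-7-enyl)-1,2-dioxolan-3-ylium ion | C=CCCCCCC[C@@]1(C)CC(C)=[O+]O1 | intermediate (not isolated)
13 | methyl 2-[(3R,5S)-3,5-dimethyl-5-(oct-7-enyl)-1,2-dioxolan-3-yl]acetate | C=CCCCCCC[C@@]1(C)C[C@](C)(CC(=O)OC)OO1 | intermediate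
14 | (E)-but-2-enal (crotonaldehyde) | C/C=C/C=O | starting material
15 | methyl 2-[(3R,5S)-3,5-dimethyl-5-[(7E)-9-oxonon-7-enyl]-1,2-dioxolan-3-yl]acetate | O=C/C=C/CCCCCC[C@@]1(C)C[C@](C)(CC(=O)OC)OO1 | intermediate
16 | (Z)-hex-3-en-1-ol | CC/C=C\CCO | starting material
17 | 2-mercaptobenzothiazole | Sc1nc2ccccc2s1 | starting material
18 | 2-[(3Z)-hex-3-enylsulfanyl]-1,3-benzothiazole | CC/C=C\CCSc1nc2ccccc2s1 | intermediate
19 | 2-[(3Z)-hex-3-enylsulfonyl]-1,3-benzothiazole | CC/C=C\CCS(=O)(=O)c1nc2ccccc2s1 | intermediate
20 | methyl 2-[(3R,5S)-3,5-dimethyl-5-[(7E,9E,12Z)-pentadeca-7,9,12-trienyl]-1,2-dioxolan-3-yl]acetate | CC/C=C\C/C=C/C=C/CCCCCC[C@@]1(C)C[C@](C)(CC(=O)OC)OO1 | target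

Total step count: 10. Longest linear sequence: 8 steps (steps 1–7 and 10, from 8-bromooct-1-ene); steps 8–9 form the sulfone branch.

Steps most likely to fail

1. Step 4 (the proposed new method).
What may go wrong:
- Hydrogen peroxide may add only slowly to the doubly alkylated β-carbon, so that epoxide formation or simple catalyst turnover without addition competes.
- The iminium ion may lose its E geometry through the dienamine, so that both faces are presented and enantiofacial control at C5 erodes.

The fallback uses known chemistry, sets out from 6 and returns at 13. Enone 6 is treated with aqueous hydrogen peroxide and a catalytic amount of LiOH in MeOH/THF at 0 °C, the long-established base-mediated peroxidation of β,β-dialkyl enones. This should give racemic 3,5-dimethyl-5-(oct-7-enyl)-1,2-dioxolan-3-ol F1. The conditions of steps 5 and 6 then lead through racemic 3-methoxy-3,5-dimethyl-5-(oct-7-enyl)-1,2-dioxolane F2 to racemic methyl 2-[(3R*,5S*)-3,5-dimethyl-5-(oct-7-enyl)-1,2-dioxolan-3-yl]acetate F3. Its enantiomers are separated by preparative chromatography on an amylose tris(3,5-dimethylphenylcarbamate) phase. The (3R,5S) enantiomer is 13.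

2. Step 6.
What may go wrong:
- Facial discrimination at the planar C3 cation may be poor, because the methyl and the primary alkyl chain on C5 differ little in size.
- The Lewis acid may ionise the tertiary C5–O1 bond and fragment the ring.

The fallback sets out from 10 and returns at 13. Step 6 is run as written and the unwanted epimer, methyl 2-[(3S,5S)-3,5-dimethyl-5-(oct-7-enyl)-1,2-dioxolan-3-yl]acetate F4, is kept and recycled. With Et2NH in CF3CH2OH (or catalytic DBU in MeOH) the ester enolate of F4 expels the peroxide oxygen from C3 (E1cB). This gives the ring-opened methyl (5S)-5-hydroperoxy-3,5-dimethyltrideca-2,12-dienoate F5. F5 recloses by 5-exo-trig conjugate addition of the hydroperoxide to the enoate (intramolecular oxa-Michael addition) to a mixture of 13 and F4. Separation and re-submission of F4 should converge the material on 13, with C3 now set under equilibrium control through C3–O2 bond formation instead of by kinetic C–C bond formation.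

3. Step 10.
What may go wrong:
- Deprotonation α to the ester may be followed by β-elimination of the peroxide and ring opening.
- The enal may be enolised at its γ-position.
- The sulfonyl carbanion may attack the O–O bond.
- E selectivity at C9′=C10′ may be incomplete.

The fallback sets out from 13 and 16 and returns at 20. Cross-metathesis of 13 with vinylboronic acid pinacol ester (second-generation Grubbs catalyst, CH2Cl2, 40 °C) should give methyl 2-[(3R,5S)-3,5-dimethyl-5-[(7E)-8-(4,4,5,5-tetramethyl-1,3,2-dioxaborolan-2-yl)oct-7-enyl]-1,2-dioxolan-3-yl]acetate F6. Alcohol 16 is oxidised with Dess–Martin periodinane to (Z)-hex-3-enal F7, which is used at once in a Takai iodo-olefination (CrCl2, CHI3, THF, 0 °C) to give (1E,4Z)-1-iodohepta-1,4-diene F8. Suzuki–Miyaura coupling of F6 with F8 (PdCl2(dppf), aq. K3PO4, THF, 23 °C) joins C8′ to C9′ with retention of both alkene geometries and gives 20. This replaces the amide base by aqueous phosphate.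

Further compounds
F1 | step 4 | racemic 3,5-dimethyl-5-(oct-7-enyl)-1,2-dioxolan-3-ol | C=CCCCCCCC1(C)CC(C)(O)OO1
F2 | step 4 | racemic 3-methoxy-3,5-dimethyl-5-(oct-7-enyl)-1,2-dioxolane | C=CCCCCCCC1(C)CC(C)(OC)OO1
F3 | step 4 | racemic methyl 2-[(3R*,5S*)-3,5-dimethyl-5-(oct-7-enyl)-1,2-dioxolan-3-yl]acetate (13 together with its 3S,5R enantiomer) | C=CCCCCCC[C@@]1(C)C[C@](C)(CC(=O)OC)OO1.C=CCCCCCC[C@]1(C)C[C@@](C)(CC(=O)OC)OO1
F4 | step 6 | methyl 2-[(3S,5S)-3,5-dimethyl-5-(oct-7-enyl)-1,2-dioxolan-3-yl]acetate | C=CCCCCCC[C@@]1(C)C[C@@](C)(CC(=O)OC)OO1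
F5 | step 6 | methyl (5S)-5-hydroperoxy-3,5-dimethyltrideca-2,12-dienoate (either C2 geometry) | C=CCCCCCC[C@](C)(OO)CC(C)=CC(=O)OC
F6 | step 10 | methyl 2-[(3R,5S)-3,5-dimethyl-5-[(7E)-8-(4,4,5,5-tetramethyl-1,3,2-dioxaborolan-2-yl)oct-7-enyl]-1,2-dioxolan-3-yl]acetate | CC1(C)OB(/C=C/CCCCCC[C@@]2(C)C[C@](C)(CC(=O)OC)OO2)OC1(C)C
F7 | step 10 | (Z)-hex-3-enal | CC/C=C\CC=O
F8 | step 10 | (1E,4Z)-1-iodohepta-1,4-diene | CC/C=C\C/C=C/I
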